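## Retrosynthetic overview

1. **Numbering and feature.** Ring A is the arene C1–C6: C1 bears C7H2O, C3 bears O3, C4 bears C8. Ring B is the oxirane C8–C9–O. C10 is the CH2OAc on C8, and C2'' is the α-carbon of the 2-methylbutanoate. In ring B, C9 carries two hydrogens and no carbon substituent, and its only heavy-atom neighbours are the quaternary C8 and the ring oxygen. Taking out that one CH2 leaves an aryl ketone C8=O.
2. **Endgame.** The O3 angelate goes on last, onto a phenol released from an allyl ether. The O10 acetate is traced back to a silyl ether. Neither acyl group would survive a basic ylide.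
3. **Key disconnection.** C8–C9 and C9–O are cut back to a 2-silyloxy-1-arylethanone plus dimethyloxosulfonium methylide. A LaLi3(binaphthoxide)3 catalyst sets C8.
4. **Ketone.** It is cut at C4–C8 into an arylmagnesium and a silyloxyacetic Weinreb amide. The arylmagnesium comes from methyl 3-hydroxy-4-iodobenzoate by allylation, reduction and esterification with (R)-2-methylbutanoic acid, which supplies C2''.
5. **Ring order.** Ring A is bought. Ring B is the only ring formed, in step 7.

Key step: step 7

Assumption: the ketone face opened by a given hand of BINOL cannot be carried over safely from methyl ketones, because the ortho-allyloxy oxygen can act as a second donor to lanthanum; the enantiomer of BINOL is chosen so that 15 is formed, the configuration of the first batch of oxirane is to be checked against material from the tartrate-controlled epoxidation described under the fallbacks, and both hands of BINOL are equally available.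

## Route

**Step 1**
Reactants: 1 methyl 3-hydroxy-4-iodobenzoate
Product: 2 methyl 3-(allyloxy)-4-iodobenzoate
Conditions: allyl bromide, K2CO3, DMF, rt
Reagents that add atoms: allyl bromide, C=CCBr
Why: Williamson ether synthesis, in which the phenoxide made by K2CO3 displaces bromide while the aryl iodide and methyl ester stay inert; the allyl ether is chosen because it withstands hydride, Grignard reagent, ylide and fluoride and can later be removed without acid or strong base.

**Step 2**
Reactants: 2 methyl 3-(allyloxy)-4-iodobenzoate
Product: 3 [3-(allyloxy)-4-iodophenyl]methanol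
Conditions: iBu2AlH (2.5 equiv), CH2Cl2, −78 → 0 °C; aq potassium sodium tartrate
Reagents that add atoms: none
Why: Ester-to-alcohol reduction by two hydride transfers from iBu2AlH, which at low temperature spares the aryl–iodine bond and the terminal alkene, whereas LiAlH4 could cause hydrodeiodination.

**Step 3**
Reactants: 3 [3-(allyloxy)-4-iodophenyl]methanol; 4 (R)-2-methylbutanoic acid
Product: 5 3-(allyloxy)-4-iodobenzyl (2R)-2-methylbutanoate
Conditions: EDC·HCl, DMAP (10 mol %), CH2Cl2, 0 °C → rt
Reagents that add atoms: none
Why: Steglich-type carbodiimide esterification of an unhindered primary benzylic alcohol, which brings in C2'' with the R configuration of acid 4; the low DMAP charge and temperature should keep the activated acid from epimerising through a ketene or enol.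

**Step 4**
Reactants: 6 methyl glycolate
Product: 7 methyl 2-[(tert-butyldimethylsilyl)oxy]acetate
Conditions: TBSCl, imidazole, CH2Cl2, rt
Reagents that add atoms: tert-butyldimethylsilyl chloride, C[Si](C)(Cl)C(C)(C)C
Why: Imidazole-promoted silylation of a primary alcohol, a routine protection that makes O10 inert to Grignard reagent and ylide.

**Step 5**
Reactants: 7 methyl 2-[(tert-butyldimethylsilyl)oxy]acetate
Product: 8 2-[(tert-butyldimethylsilyl)oxy]-N-methoxy-N-methylacetamide
Conditions: MeNH(OMe)·HCl, iPrMgCl, THF, −20 → 0 °C
Reagents that add atoms: N,O-dimethylhydroxylamine hydrochloride, CNOC.Cl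
Why: Weinreb amide formation by aminolysis of the methyl ester with the chloromagnesium amide made in the flask from MeNH(OMe)·HCl and iPrMgCl, conditions under which a silyl ether is stable.

**Step 6**
Reactants: 5 3-(allyloxy)-4-iodobenzyl (2R)-2-methylbutanoate; 8 2-[(tert-butyldimethylsilyl)oxy]-N-methoxy-N-methylacetamide
Product: 11 3-(allyloxy)-4-{2-[(tert-butyldimethylsilyl)oxy]acetyl}benzyl (2R)-2-methylbutanoate, via arylmagnesium chloride 9 (not isolated), via chloromagnesium hemiaminal chelate 10 (not isolated)
Conditions: iPrMgCl·LiCl (1.1 equiv), THF, −30 °C; then 8 (1.3 equiv), −30 → 0 °C; aq NH4Cl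
Reagents that add atoms: none
Why: Iodine–magnesium exchange with iPrMgCl·LiCl, fast on an aryl iodide next to a coordinating alkoxy group and run cold enough that the α-branched C7 ester is neither attacked nor deprotonated, followed by Weinreb ketone synthesis, in which chelate 10 survives until the quench so that C4–C8 forms without over-addition.

**Step 7**
Reactants: 11 3-(allyloxy)-4-{2-[(tert-butyldimethylsilyl)oxy]acetyl}benzyl (2R)-2-methylbutanoate; 12 trimethylsulfoxonium chloride
Product: 15 3-(allyloxy)-4-[(2R)-2-{[(tert-butyldimethylsilyl)oxy]methyl}oxiran-2-yl]benzyl (2R)-2-methylbutanoate, via dimethyloxosulfonium methylide 13 (not isolated), via sulfoxonium betaine 14 (not isolated)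
Conditions: 12, NaH, THF, reflux, filtered under Ar (salt-free solution of 13, 1.2 equiv); 11, LaLi3(binaphthoxide)3 (10 mol %, antipode giving the drawn C8 configuration, from La(OiPr)3/BINOL/BuLi 1:3:3, iPrOH stripped in vacuo), (2,4,6-(MeO)3C6H2)3P=O (10 mol %), MS 5Å, THF, rt
Reagents that add atoms: none
Why: This is the catalytic asymmetric Corey–Chaykovsky epoxidation, a reaction type established for aryl and alkyl methyl ketones and, less selectively, for ethyl and propyl ketones, used here on an aryl ketone whose small arm is CH2OTBS. The carbonyl oxygen of 11 binds to the trivalent lanthanum centre, whose coordination sphere is adjusted by the phosphine oxide, while a lithium binaphthoxide site holds the oxygen of ylide 13, so that the ylide carbon is delivered to one face of C8 and forms C8–C9 (betaine 14). The C8 alkoxide of 14 then expels dimethyl sulfoxide from C9 in a 3-exo-tet substitution that forms C9–O and closes ring B without touching C8. C8 is therefore fixed in the addition step by the binaphthoxide pocket, which has to tell the ortho-allyloxyaryl group, twisted out of the carbonyl plane and thus broad, from the slim CH2 of the silyloxymethyl arm. The step needs chemoselectivity for the ketone: the stabilised ylide (1.2 equiv, rt) should not acylate on the α-branched alkyl ester at C7, O3 is an ether and O10 a silyl ether so that no reactive acyl group is offered, enolisation of 11 is reversible and erases no stereocentre, and stripping iPrOH from the catalyst denies lanthanum alkoxide the means to transesterify C7. Holding the ylide close to one equivalent at rt also suppresses a second methylene transfer, which would expand the oxirane to an oxetane.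

**Step 8**
Reactants: 15 3-(allyloxy)-4-[(2R)-2-{[(tert-butyldimethylsilyl)oxy]methyl}oxiran-2-yl]benzyl (2R)-2-methylbutanoate
Product: 16 3-(allyloxy)-4-[(2S)-2-(hydroxymethyl)oxiran-2-yl]benzyl (2R)-2-methylbutanoate
Conditions: Bu4NF/AcOH (1:1), THF, 0 °C
Reagents that add atoms: none
Why: Fluoride-driven desilylation, buffered so that the esters and the oxirane survive; should the C10 alkoxide attack C8 (Payne rearrangement), the inversion at C8 is cancelled by the exchange of roles of C9 and C10 and the same enantiomer returns, and the descriptor reads S only because CH2OH ranks below the ring CH2.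

**Step 9**
Reactants: 16 3-(allyloxy)-4-[(2S)-2-(hydroxymethyl)oxiran-2-yl]benzyl (2R)-2-methylbutanoate
Product: 17 4-[(2R)-2-(acetoxymethyl)oxiran-2-yl]-3-(allyloxy)benzyl (2R)-2-methylbutanoate
Conditions: Ac2O, Et3N, DMAP (5 mol %), CH2Cl2, 0 °C
Reagents that add atoms: acetic anhydride, CC(=O)OC(C)=O
Why: DMAP-catalysed acetylation of the only free hydroxyl group under basic, acid-free conditions that leave the acid-sensitive benzylic oxirane closed; C8 is untouched in space and its descriptor returns to R.

**Step 10**
Reactants: 17 4-[(2R)-2-(acetoxymethyl)oxiran-2-yl]-3-(allyloxy)benzyl (2R)-2-methylbutanoate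
Product: 18 4-[(2R)-2-(acetoxymethyl)oxiran-2-yl]-3-hydroxybenzyl (2R)-2-methylbutanoate
Conditions: Pd(PPh3)4 (5 mol %), PhNHMe (1.5 equiv), degassed THF, rt; short plug of Et3N-washed SiO2; used at once
Reagents that add atoms: none
Why: Tsuji–Trost-type deallylation, in which zerovalent palladium ionises the allyl aryl ether to a π-allyl complex and phenoxide and the weakly basic amine takes up the allyl group, while the non-allylic acetate, the benzylic ester and the non-vinylic oxirane are not substrates of this catalyst at rt.

**Step 11**
Reactants: 18 4-[(2R)-2-(acetoxymethyl)oxiran-2-yl]-3-hydroxybenzyl (2R)-2-methylbutanoate; 19 angelic acid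
Product: 21 2-[(2R)-2-(acetoxymethyl)oxiran-2-yl]-5-{[(2R)-2-methylbutanoyloxy]methyl}phenyl (Z)-2-methylbut-2-enoate (target), via angelic trichlorobenzoic mixed anhydride 20 (not isolated)
Conditions: 19, 2,4,6-Cl3C6H2COCl, Et3N, toluene, rt; then 18, Et3N, 0 °C → rt, no DMAP
Reagents that add atoms: none
Why: Yamaguchi-type mixed-anhydride esterification, in which the phenol attacks the less hindered angeloyl carbonyl of 20; leaving out any nucleophilic catalyst removes the conjugate addition–elimination path by which angelates turn into tiglates, so the Z geometry of 19 should be carried into 21.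

## Compound list

| No. | Name | SMILES | Role |
|---|---|---|---|
| 1 | methyl 3-hydroxy-4-iodobenzoate | COC(=O)c1ccc(I)c(O)c1 | starting material |
| 2 | methyl 3-(allyloxy)-4-iodobenzoate | COC(=O)c1ccc(I)c(OCC=C)c1 | intermediate |
| 3 | [3-(allyloxy)-4-iodophenyl]methanol | OCc1ccc(I)c(OCC=C)c1 | intermediate |
| 4 | (R)-2-methylbutanoic acid | OC(=O)[C@H](C)CC | starting material |
| 5 | 3-(allyloxy)-4-iodobenzyl (2R)-2-methylbutanoate | C=CCOc1cc(COC(=O)[C@H](C)CC)ccc1I | intermediate |
| 6 | methyl glycolate | COC(=O)CO | starting material |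
| 7 | methyl 2-[(tert-butyldimethylsilyl)oxy]acetate | COC(=O)CO[Si](C)(C)C(C)(C)C | intermediate |
| 8 | 2-[(tert-butyldimethylsilyl)oxy]-N-methoxy-N-methylacetamide | CON(C)C(=O)CO[Si](C)(C)C(C)(C)C | intermediate |
| 9 | {2-(allyloxy)-4-[((2R)-2-methylbutanoyloxy)methyl]phenyl}magnesium chloride (LiCl complex) | C=CCOc1cc(COC(=O)[C@H](C)CC)ccc1[Mg]Cl | intermediate |
| 10 | chloromagnesium hemiaminal chelate, adduct of 9 to 8 (carbinol centre unassigned, lost on quench) | C=CCOc1cc(COC(=O)[C@H](C)CC)ccc1C(O[Mg]Cl)(CO[Si](C)(C)C(C)(C)C)N(C)OC | intermediate |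
| 11 | 3-(allyloxy)-4-{2-[(tert-butyldimethylsilyl)oxy]acetyl}benzyl (2R)-2-methylbutanoate | C=CCOc1cc(COC(=O)[C@H](C)CC)ccc1C(=O)CO[Si](C)(C)C(C)(C)C | intermediate |
| 12 | trimethylsulfoxonium chloride | C[S+](C)(C)=O.[Cl-] | starting material |
| 13 | dimethyloxosulfonium methylide | CS(C)(=O)=C | intermediate |
| 14 | sulfoxonium betaine, C8 arranged as in 15 (formally S) | C=CCOc1cc(COC(=O)[C@H](C)CC)ccc1[C@]([O-])(CO[Si](C)(C)C(C)(C)C)C[S+](C)(C)=O | intermediate |
| 15 | 3-(allyloxy)-4-[(2R)-2-{[(tert-butyldimethylsilyl)oxy]methyl}oxiran-2-yl]benzyl (2R)-2-methylbutanoate | C=CCOc1cc(COC(=O)[C@H](C)CC)ccc1[C@]1(CO[Si](C)(C)C(C)(C)C)CO1 | intermediate |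
| 16 | 3-(allyloxy)-4-[(2S)-2-(hydroxymethyl)oxiran-2-yl]benzyl (2R)-2-methylbutanoate | C=CCOc1cc(COC(=O)[C@H](C)CC)ccc1[C@]1(CO)CO1 | intermediate |
| 17 | 4-[(2R)-2-(acetoxymethyl)oxiran-2-yl]-3-(allyloxy)benzyl (2R)-2-methylbutanoate | C=CCOc1cc(COC(=O)[C@H](C)CC)ccc1[C@]1(COC(C)=O)CO1 | intermediate |
| 18 | 4-[(2R)-2-(acetoxymethyl)oxiran-2-yl]-3-hydroxybenzyl (2R)-2-methylbutanoate | Oc1cc(COC(=O)[C@H](C)CC)ccc1[C@]1(COC(C)=O)CO1 | intermediate |
| 19 | angelic acid, (Z)-2-methylbut-2-enoic acid | C/C=C(/C)C(=O)O | starting material |
| 20 | (Z)-2-methylbut-2-enoic 2,4,6-trichlorobenzoic anhydride | C/C=C(/C)C(=O)OC(=O)c1c(Cl)cc(Cl)cc1Cl | intermediate |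
| 21 | 2-[(2R)-2-(acetoxymethyl)oxiran-2-yl]-5-{[(2R)-2-methylbutanoyloxy]methyl}phenyl (Z)-2-methylbut-2-enoate | C/C=C(/C)C(=O)Oc1cc(COC(=O)[C@H](C)CC)ccc1[C@]1(COC(C)=O)CO1 | target |

## Step count

- Total step count: 11.
- Longest linear sequence: 9 (steps 1, 2, 3, 6, 7, 8, 9, 10, 11).

## Steps most likely to fail

**1. Step 7.**
- Facial discrimination may be poor. Both groups at the carbonyl are larger than the methyl group for which the catalyst works best.
- Two-point binding through the ortho-allyloxy oxygen may erode the induction.
- Addition to the hindered ketone may be slow.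
- The distant C2'' centre would give little help in separating C8 epimers.

The fallback sets out from 11 and comes back at 16.
- Wittig methylenation of 11 (Ph3PCH3Br, KOtBu, THF, 0 °C) would give 3-(allyloxy)-4-{3-[(tert-butyldimethylsilyl)oxy]prop-1-en-2-yl}benzyl (2R)-2-methylbutanoate F1.
- Bu4NF would free 3-(allyloxy)-4-(3-hydroxyprop-1-en-2-yl)benzyl (2R)-2-methylbutanoate F2.
- A hydroxyl-directed Sharpless asymmetric epoxidation (Ti(OiPr)4, L-(+)-diisopropyl tartrate, tBuOOH, MS 4Å, CH2Cl2, −20 °C) would then put oxygen on the alkene instead of methylene on the ketone.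
- The O-allyl alkene has no directing hydroxyl and should stay untouched.
- L-(+)-tartrate is the hand that turns allyl alcohol into (S)-glycidol. With the aryl group in place of that hydrogen, the same face corresponds to (S)-16.

**2. Step 10.**
- Once the allyl group is lost, the free phenol or phenoxide may attack C9. This opens ring B to a 2,3-dihydrobenzofuran-3-ol, which can aromatise by loss of water.
- Traces of acid or prolonged contact with palladium may isomerise the benzylic oxirane to an aldehyde (Meinwald-type rearrangement).

The fallback sets out from 17 and comes back at 21, and the phenol is never set free.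
- Palladium-catalysed hydrostannolysis (Pd(PPh3)4, Bu3SnH, CH2Cl2, rt) would deliver the covalent, weakly basic 4-[(2R)-2-(acetoxymethyl)oxiran-2-yl]-3-[(tributylstannyl)oxy]benzyl (2R)-2-methylbutanoate F3.
- Its Sn–O bond is acylated in the same flask by the preformed mixed anhydride 20.

**3. Step 11.**
- Z-to-E isomerisation of the activated angeloyl group may occur.
- Acylation of the ortho-substituted phenol may be sluggish, so that cyclisation onto the oxirane competes.
- Attack may take place at the wrong carbonyl of the anhydride.

The fallback sets out from 18 and comes back at 21, and the double bond is built after the ester bond.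
- Coupling 18 with 2-[bis(2,2,2-trifluoroethoxy)phosphoryl]propanoic acid (EDC·HCl, DMAP, CH2Cl2, 0 °C) would give 2-[(2R)-2-(acetoxymethyl)oxiran-2-yl]-5-{[(2R)-2-methylbutanoyloxy]methyl}phenyl 2-[bis(2,2,2-trifluoroethoxy)phosphoryl]propanoate F4, as a mixture at the phosphonate carbon.
- A Still–Gennari olefination (KN(SiMe3)2, 18-crown-6, THF, −78 °C; then acetaldehyde) should place the new methyl group cis to the carboxyl carbon, which is the angelate geometry.
- Only the phosphonate α-proton should be removed by one equivalent of base at that temperature.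

## Further compounds

F1 | step 7 | 3-(allyloxy)-4-{3-[(tert-butyldimethylsilyl)oxy]prop-1-en-2-yl}benzyl (2R)-2-methylbutanoate | C=CCOc1cc(COC(=O)[C@H](C)CC)ccc1C(=C)CO[Si](C)(C)C(C)(C)C
F2 | step 7 | 3-(allyloxy)-4-(3-hydroxyprop-1-en-2-yl)benzyl (2R)-2-methylbutanoate | C=CCOc1cc(COC(=O)[C@H](C)CC)ccc1C(=C)CO
F3 | step 10 | 4-[(2R)-2-(acetoxymethyl)oxiran-2-yl]-3-[(tributylstannyl)oxy]benzyl (2R)-2-methylbutanoate | CCCC[Sn](CCCC)(CCCC)Oc1cc(COC(=O)[C@H](C)CC)ccc1[C@]1(COC(C)=O)CO1
F4 | step 11 | 2-[(2R)-2-(acetoxymethyl)oxiran-2-yl]-5-{[(2R)-2-methylbutanoyloxy]methyl}phenyl 2-[bis(2,2,2-trifluoroethoxy)phosphoryl]propanoate | CC(P(=O)(OCC(F)(F)F)OCC(F)(F)F)C(=O)Oc1cc(COC(=O)[C@H](C)CC)ccc1[C@]1(COC(C)=O)CO1
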